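**Retrosynthetic overview**
- The cyclohexenone is closed last, by intramolecular aldol condensation of a 1,5-diketone; only a silyl ether is removed afterwards.
- The 1,5-diketone is unmasked by retro-aldol opening of a cyclobutanol that is assembled in one flask from three pieces: a bicyclic cyclobutanone (as enolate), the chroman acetaldehyde (aldol acceptor) and a protected hydroxy-isopentyl Grignard reagent (1,2-addition).
- Key step: the cyclobutanone, cis-1,5-dimethylbicyclo[3.2.0]heptan-6-one, comes from an acyclic amide by intramolecular [2+2] cycloaddition of a chiral keteniminium ion onto a 1,1-disubstituted alkene. The cyclopentane ring, the cyclobutane ring and both quaternary stereocentres form in one operation.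
- The chroman aldehyde comes from an o-(3-methylbut-3-enyl)phenol by enantioselective palladium-catalysed Wacker cyclisation/carbonylation (pyran ring and C2 stereocentre), then partial reduction.
- Ring order: pyran ring of the chroman (own branch); cyclopentane and cyclobutane together; cyclobutane opened; cyclohexenone last.

Assumption: the auxiliary enantiomer in step 3 is the one that delivers the (1S,5S) cyclobutanone, and (S,S)-Bn-BOXAX is taken to give the (S)-chroman ester; each sense is checked on the first chiral product and the antipodal ligand is used if that of step 6 is reversed.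

**Step 1**
Reactants: 1 propanoyl chloride; 2 trans-2,5-dimethylpyrrolidine (of the handedness required for 9)
Product: 3 1-(trans-2,5-dimethylpyrrolidin-1-yl)propan-1-one
Conditions: 2 M NaOH (aq), CH2Cl2, 0 °C → rt
Reagents that add atoms: none
Why: Schotten–Baumann N-acylation of the secondary amine by the acid chloride; no new stereocentre.

**Step 2**
Reactants: 3 1-(trans-2,5-dimethylpyrrolidin-1-yl)propan-1-one; 4 5-bromo-2-methylpent-1-ene
Product: 6 1-(trans-2,5-dimethylpyrrolidin-1-yl)-2,6-dimethylhept-6-en-1-one, via lithium enolate 5 (not isolated)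
Conditions: LiN(i-Pr)2 (1.1 equiv), THF, −78 °C; then 4 (1.2 equiv), −78 → 0 °C
Reagents that add atoms: none
Why: Amide enolate alkylation (SN2 at the primary bromide); the new α-centre is immaterial because it becomes sp2 in step 3.

**Step 3**
Reactants: 6 1-(trans-2,5-dimethylpyrrolidin-1-yl)-2,6-dimethylhept-6-en-1-one
Product: 9 (1S,5S)-1,5-dimethylbicyclo[3.2.0]heptan-6-one, via keteniminium triflate 7 (not isolated), via cyclobutaniminium triflate 8 (not isolated)
Conditions: (CF3SO2)2O (1.2 equiv), 2,4,6-collidine (1.3 equiv), ClCH2CH2Cl, 0 → 80 °C; then H2O, 60 °C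
Reagents that add atoms: water, O
Why: Ghosez-type intramolecular keteniminium–alkene [2+2] cycloaddition: the electrophilic central carbon bonds to the terminal CH2 (cation character at the tertiary internal carbon) and the three-carbon tether closes the cyclopentane, so the fusion and hence the two methyls must be cis, while the C2-symmetric pyrrolidine differentiates the faces of the keteniminium and sets both quaternary centres in the absolute sense; hydrolysis of the iminium salt gives the ketone and returns 2.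

**Step 4**
Reactants: 10 4-methoxy-2-methylphenol
Product: 11 2-bromo-4-methoxy-6-methylphenol
Conditions: N-bromosuccinimide (1.0 equiv), i-Pr2NH (10 mol %), CH2Cl2, −20 → 0 °C
Reagents that add atoms: N-bromosuccinimide, O=C1CCC(=O)N1Br
Why: Electrophilic aromatic bromination at the only free position ortho to the hydroxyl group (para is blocked and OH directs more strongly than OMe).

**Step 5**
Reactants: 11 2-bromo-4-methoxy-6-methylphenol; 12 4-bromo-2-methylbut-1-ene
Product: 14 4-methoxy-2-methyl-6-(3-methylbut-3-en-1-yl)phenol, via alkylzinc bromide 13 (not isolated)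
Conditions: 12, Zn dust, LiCl, THF, 40 °C; then 11, Pd(OAc)2 (2 mol %), SPhos (4 mol %), THF, 25 → 50 °C, zinc reagent (1.5 equiv) added slowly
Reagents that add atoms: none
Why: Negishi sp2–sp3 cross-coupling; the primary alkylzinc halide tolerates the free phenol under slow addition and the bulky biarylphosphine suppresses β-hydride elimination.

**Step 6**
Reactants: 14 4-methoxy-2-methyl-6-(3-methylbut-3-en-1-yl)phenol
Product: 15 methyl 2-[(2S)-6-methoxy-2,8-dimethyl-3,4-dihydro-2H-chromen-2-yl]acetate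
Conditions: Pd(OCOCF3)2 (10 mol %), (S,S)-Bn-BOXAX (20 mol %), p-benzoquinone (4 equiv), CO (1 atm), MeOH, rt
Reagents that add atoms: carbon monoxide, [C-]#[O+]; methanol, CO
Why: Enantioselective domino Wacker cyclisation/carbonylation: ligand-controlled 6-exo oxypalladation of the 1,1-disubstituted alkene sets the quaternary C2, the resulting σ-alkylpalladium has no β-hydrogen and therefore inserts CO and is methanolysed, and benzoquinone returns zerovalent palladium to divalent palladium.

**Step 7**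
Reactants: 15 methyl 2-[(2S)-6-methoxy-2,8-dimethyl-3,4-dihydro-2H-chromen-2-yl]acetate
Product: 16 2-[(2S)-6-methoxy-2,8-dimethyl-3,4-dihydro-2H-chromen-2-yl]acetaldehyde
Conditions: i-Bu2AlH (1.1 equiv), CH2Cl2, −78 °C; aq. potassium sodium tartrate
Reagents that add atoms: none
Why: Partial reduction of the ester stops at the aldehyde because the tetrahedral aluminium hemiacetal survives at −78 °C; C2 is untouched.

**Step 8**
Reactants: 17 4-bromo-2-methylbutan-2-ol
Product: 18 [(4-bromo-2-methylbutan-2-yl)oxy]triethylsilane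
Conditions: Et3SiOSO2CF3 (1.2 equiv), 2,6-lutidine (1.5 equiv), CH2Cl2, −78 → 0 °C
Reagents that add atoms: triethylsilyl trifluoromethanesulfonate, CC[Si](CC)(CC)OS(=O)(=O)C(F)(F)F
Why: O-silylation of the tertiary alcohol with the silyl triflate gives an ether that survives Grignard formation.

**Step 9**
Reactants: 9 (1S,5S)-1,5-dimethylbicyclo[3.2.0]heptan-6-one; 16 2-[(2S)-6-methoxy-2,8-dimethyl-3,4-dihydro-2H-chromen-2-yl]acetaldehyde; 18 [(4-bromo-2-methylbutan-2-yl)oxy]triethylsilane
Product: 22 (1S,5S)-7-{1-hydroxy-2-[(2S)-6-methoxy-2,8-dimethyl-3,4-dihydro-2H-chromen-2-yl]ethyl}-1,5-dimethyl-6-[3-methyl-3-(triethylsilyloxy)butyl]bicyclo[3.2.0]heptan-6-ol, via Grignard reagent 19 (not isolated), via cyclobutanone lithium enolate 20 (not isolated), via lithium aldolate 21 (not isolated)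
Conditions: flask A: 18, Mg, THF, 40 °C, then anhydrous CeCl3, THF, −78 °C; flask B: 9, LiN(i-Pr)2 (1.05 equiv), THF, −78 °C, then 16 (1.0 equiv), −78 °C, 20 min; B into A (2.5 equiv of 19), −78 → −40 °C; then H2O
Reagents that add atoms: none
Why: Directed aldol addition of the only enolisable position of 9 to aldehyde 16, then CeCl3-mediated Grignard 1,2-addition to the strained cyclobutanone carbonyl of aldolate 21 (the weakly basic cerium-modified reagent limits enolisation and retro-aldol); 22 forms as a mixture at its three new centres, all of which are erased in step 10, while the quaternary centres and chroman C2 are untouched.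

**Step 10**
Reactants: 22 (1S,5S)-7-{1-hydroxy-2-[(2S)-6-methoxy-2,8-dimethyl-3,4-dihydro-2H-chromen-2-yl]ethyl}-1,5-dimethyl-6-[3-methyl-3-(triethylsilyloxy)butyl]bicyclo[3.2.0]heptan-6-ol
Product: 26 (3aS,7aS)-5-(2-hydroxy-2-methylpropyl)-6-{[(2S)-6-methoxy-2,8-dimethyl-3,4-dihydro-2H-chromen-2-yl]methyl}-3a,7a-dimethyl-1,2,3,3a,7,7a-hexahydro-4H-inden-4-one, via β-keto cyclobutanol 23 (not isolated), via 1,5-diketone 24 (not isolated), via silyl ether 25 (not isolated)
Conditions: Dess–Martin periodinane (1.3 equiv), CH2Cl2, 0 °C → rt; then MeOH, KOH (excess), 0 → 40 °C; then 2 M HCl to pH 1, rt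
Reagents that add atoms: none
Why: Dess–Martin oxidation touches only the secondary alcohol; hydroxide then drives strain-releasing retro-aldol opening of 23 to 1,5-diketone 24, whose intramolecular aldol condensation (the CH2 next to the hindered ketone attacks the unhindered ketone, six-membered ring, E1cB dehydration to the conjugated tetrasubstituted enone) gives 25, and dilute HCl cleaves the tertiary silyl ether; no stereocentre is made or broken.

**Compound list**
1 | propanoyl chloride | CCC(=O)Cl | starting material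
2 | trans-2,5-dimethylpyrrolidine (one enantiomer; auxiliary stereochemistry not shown in 2, 3 and 5–8) | CC1CCC(C)N1 | starting material
3 | 1-(trans-2,5-dimethylpyrrolidin-1-yl)propan-1-one | CCC(=O)N1C(C)CCC1C | intermediate
4 | 5-bromo-2-methylpent-1-ene | C=C(C)CCCBr | starting material
5 | lithium (Z)-1-(trans-2,5-dimethylpyrrolidin-1-yl)prop-1-en-1-olate | [Li+].[O-]/C(=C\C)N1C(C)CCC1C | intermediate
6 | 1-(trans-2,5-dimethylpyrrolidin-1-yl)-2,6-dimethylhept-6-en-1-one (both C2 epimers) | C=C(C)CCCC(C)C(=O)N1C(C)CCC1C | intermediate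
7 | trans-1-(2,6-dimethylhepta-1,6-dien-1-ylidene)-2,5-dimethylpyrrolidin-1-ium trifluoromethanesulfonate | C=C(C)CCCC(C)=C=[N+]1C(C)CCC1C.[O-]S(=O)(=O)C(F)(F)F | intermediate
8 | trans-1-[(1S,5S)-1,5-dimethylbicyclo[3.2.0]heptan-6-ylidene]-2,5-dimethylpyrrolidin-1-ium trifluoromethanesulfonate | CC1CCC(C)[N+]1=C2[C@@]3(C)CCC[C@@]3(C)C2.[O-]S(=O)(=O)C(F)(F)F | intermediate
9 | (1S,5S)-1,5-dimethylbicyclo[3.2.0]heptan-6-one | O=C1[C@@]2(C)CCC[C@@]2(C)C1 | intermediate
10 | 4-methoxy-2-methylphenol | COc1ccc(O)c(C)c1 | starting material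
11 | 2-bromo-4-methoxy-6-methylphenol | COc1cc(C)c(O)c(Br)c1 | intermediate
12 | 4-bromo-2-methylbut-1-ene | C=C(C)CCBr | starting material
13 | (3-methylbut-3-en-1-yl)zinc bromide | C=C(C)CC[Zn]Br | intermediate
14 | 4-methoxy-2-methyl-6-(3-methylbut-3-en-1-yl)phenol | COc1cc(C)c(O)c(CCC(C)=C)c1 | intermediate
15 | methyl 2-[(2S)-6-methoxy-2,8-dimethyl-3,4-dihydro-2H-chromen-2-yl]acetate | COC(=O)C[C@]1(C)CCc2cc(OC)cc(C)c2O1 | intermediate
16 | 2-[(2S)-6-methoxy-2,8-dimethyl-3,4-dihydro-2H-chromen-2-yl]acetaldehyde | O=CC[C@]1(C)CCc2cc(OC)cc(C)c2O1 | intermediate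
17 | 4-bromo-2-methylbutan-2-ol | CC(C)(O)CCBr | starting material
18 | [(4-bromo-2-methylbutan-2-yl)oxy]triethylsilane | CC[Si](CC)(CC)OC(C)(C)CCBr | intermediate
19 | [3-methyl-3-(triethylsilyloxy)butyl]magnesium bromide | CC[Si](CC)(CC)OC(C)(C)CC[Mg]Br | intermediate
20 | lithium (1S,5S)-1,5-dimethylbicyclo[3.2.0]hept-6-en-6-olate | [Li+].[O-]C1[C@@]2(C)CCC[C@@]2(C)C=1 | intermediate
21 | lithium 1-[(1S,5S)-1,5-dimethyl-6-oxobicyclo[3.2.0]heptan-7-yl]-2-[(2S)-6-methoxy-2,8-dimethyl-3,4-dihydro-2H-chromen-2-yl]ethan-1-olate | O=C1[C@@]2(C)CCC[C@@]2(C)C1C([O-])C[C@]3(C)CCc4cc(OC)cc(C)c4O3.[Li+] | intermediate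
22 | (1S,5S)-7-{1-hydroxy-2-[(2S)-6-methoxy-2,8-dimethyl-3,4-dihydro-2H-chromen-2-yl]ethyl}-1,5-dimethyl-6-[3-methyl-3-(triethylsilyloxy)butyl]bicyclo[3.2.0]heptan-6-ol (mixture at C6, C7 and the side-chain carbinol) | CC[Si](CC)(CC)OC(C)(C)CCC1(O)[C@@]2(C)CCC[C@@]2(C)C1C(O)C[C@]3(C)CCc4cc(OC)cc(C)c4O3 | intermediate
23 | 1-{(1S,5S)-6-hydroxy-1,5-dimethyl-6-[3-methyl-3-(triethylsilyloxy)butyl]bicyclo[3.2.0]heptan-7-yl}-2-[(2S)-6-methoxy-2,8-dimethyl-3,4-dihydro-2H-chromen-2-yl]ethan-1-one | CC[Si](CC)(CC)OC(C)(C)CCC1(O)[C@@]2(C)CCC[C@@]2(C)C1C(=O)C[C@]3(C)CCc4cc(OC)cc(C)c4O3 | intermediate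
24 | 1-[(1S,2S)-2-{3-[(2S)-6-methoxy-2,8-dimethyl-3,4-dihydro-2H-chromen-2-yl]-2-oxopropyl}-1,2-dimethylcyclopentyl]-4-methyl-4-(triethylsilyloxy)pentan-1-one | CC[Si](CC)(CC)OC(C)(C)CCC(=O)[C@@]1(C)CCC[C@@]1(C)CC(=O)C[C@]2(C)CCc3cc(OC)cc(C)c3O2 | intermediate
25 | (3aS,7aS)-6-{[(2S)-6-methoxy-2,8-dimethyl-3,4-dihydro-2H-chromen-2-yl]methyl}-3a,7a-dimethyl-5-[2-methyl-2-(triethylsilyloxy)propyl]-1,2,3,3a,7,7a-hexahydro-4H-inden-4-one | COc1cc(C)c2c(c1)CC[C@@](C)(CC1=C(CC(C)(C)O[Si](CC)(CC)CC)C(=O)[C@@]3(C)CCC[C@@]3(C)C1)O2 | intermediate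
26 | (3aS,7aS)-5-(2-hydroxy-2-methylpropyl)-6-{[(2S)-6-methoxy-2,8-dimethyl-3,4-dihydro-2H-chromen-2-yl]methyl}-3a,7a-dimethyl-1,2,3,3a,7,7a-hexahydro-4H-inden-4-one (CNP0224132.2) | COc1cc(C)c2c(c1)CC[C@@](C)(CC1=C(CC(C)(C)O)C(=O)[C@@]3(C)CCC[C@@]3(C)C1)O2 | target

**Step count and risks**
Total steps: 10. Longest linear sequence: 6 (steps 4, 5, 6, 7, 9, 10).

Step 3 is the first risk. The tetrasubstituted keteniminium ion may cyclise slowly, the tertiary cation may lose a proton instead of closing, or the face selectivity may be lower than for unsubstituted analogues. The fallback sets out from commercial (2R,5R)-2,5-dimethylpyrrolidine F11 and comes back at 9. Amine F11 is acylated with acetyl chloride (aq. NaOH, CH2Cl2) to N-acetyl amide F1. (CF3SO2)2O and collidine convert F1 into the unsubstituted keteniminium triflate F2, which is trapped intermolecularly by commercial 1,2-dimethylcyclopentene in a [2+2] cycloaddition. This gives iminium salt F12 and, after the hydrolysis of step 3, ketone 9. The cyclopentane is then bought and only the four-membered ring is formed, with the (2R,5R) auxiliary controlling which alkene carbon takes the iminium carbon.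

Step 9 is the second risk. Aldolate 21 may revert, or the Grignard reagent 19 with CeCl3 may fail to add to the hindered carbonyl next to a quaternary carbon. The fallback sets out from 9 and 15 and comes back at 24. Enolate 20 is C-acylated with ester 15 to 2-acylcyclobutanone F3, which is opened without isolation by methoxide (NaOMe, MeOH, retro-Claisen) to δ-keto ester F4. LiOH gives keto acid F5, and Ac2O with NaOAc closes it to enol lactone F6. A Fujimoto–Belleau reaction of F6 with 19 then delivers diketone 24 directly, with no oxidation step, and 24 continues through the base and acid stages of step 10.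

Step 10 is the third risk. Under hydroxide the β-aryloxy ketone 24 could open by retro-oxa-Michael reaction and erode the chroman C2 configuration, or the aldol could close the other way round. The fallback sets out from 18 and comes back at 25. Arbuzov reaction of 18 with P(OMe)3 (110 °C) gives phosphonate F7. Its α-lithio derivative (n-BuLi, THF, −78 °C) replaces 19 in the addition to aldolate 21 and gives β-hydroxy phosphonate diol F8. Dess–Martin oxidation gives β-keto cyclobutanol phosphonate F9, and LiCl with DBU in MeCN at rt opens it to β-keto phosphonate F10. F10 closes by intramolecular Horner–Wadsworth–Emmons olefination, which is regiospecific and needs only an amine base, to silyl ether 25; acid then gives 26 as in step 10.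

**Further compounds**
F1 | step 3 | 1-[(2R,5R)-2,5-dimethylpyrrolidin-1-yl]ethan-1-one | CC(=O)N1[C@H](C)CC[C@H]1C
F2 | step 3 | (2R,5R)-1-ethenylidene-2,5-dimethylpyrrolidin-1-ium trifluoromethanesulfonate | C=C=[N+]1[C@H](C)CC[C@H]1C.[O-]S(=O)(=O)C(F)(F)F
F3 | step 9 | (1S,5S)-7-{[(2S)-6-methoxy-2,8-dimethyl-3,4-dihydro-2H-chromen-2-yl]acetyl}-1,5-dimethylbicyclo[3.2.0]heptan-6-one | O=C1[C@@]2(C)CCC[C@@]2(C)C1C(=O)C[C@]3(C)CCc4cc(OC)cc(C)c4O3
F4 | step 9 | methyl (1S,2S)-2-{3-[(2S)-6-methoxy-2,8-dimethyl-3,4-dihydro-2H-chromen-2-yl]-2-oxopropyl}-1,2-dimethylcyclopentane-1-carboxylate | COC(=O)[C@@]1(C)CCC[C@@]1(C)CC(=O)C[C@]2(C)CCc3cc(OC)cc(C)c3O2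
F5 | step 9 | (1S,2S)-2-{3-[(2S)-6-methoxy-2,8-dimethyl-3,4-dihydro-2H-chromen-2-yl]-2-oxopropyl}-1,2-dimethylcyclopentane-1-carboxylic acid | OC(=O)[C@@]1(C)CCC[C@@]1(C)CC(=O)C[C@]2(C)CCc3cc(OC)cc(C)c3O2
F6 | step 9 | (4aS,7aS)-3-{[(2S)-6-methoxy-2,8-dimethyl-3,4-dihydro-2H-chromen-2-yl]methyl}-4a,7a-dimethyl-5,6,7,7a-tetrahydrocyclopenta[c]pyran-1(4aH)-one | O=C1[C@@]2(C)CCC[C@@]2(C)C=C(C[C@]3(C)CCc4cc(OC)cc(C)c4O3)O1
F7 | step 10 | dimethyl [3-methyl-3-(triethylsilyloxy)butyl]phosphonate | COP(=O)(OC)CCC(C)(C)O[Si](CC)(CC)CC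
F8 | step 10 | dimethyl {1-[(1S,5S)-6-hydroxy-7-{1-hydroxy-2-[(2S)-6-methoxy-2,8-dimethyl-3,4-dihydro-2H-chromen-2-yl]ethyl}-1,5-dimethylbicyclo[3.2.0]heptan-6-yl]-3-methyl-3-(triethylsilyloxy)butyl}phosphonate | COP(=O)(OC)C(CC(C)(C)O[Si](CC)(CC)CC)C1(O)[C@@]2(C)CCC[C@@]2(C)C1C(O)C[C@]3(C)CCc4cc(OC)cc(C)c4O3
F9 | step 10 | dimethyl {1-[(1S,5S)-6-hydroxy-7-{[(2S)-6-methoxy-2,8-dimethyl-3,4-dihydro-2H-chromen-2-yl]acetyl}-1,5-dimethylbicyclo[3.2.0]heptan-6-yl]-3-methyl-3-(triethylsilyloxy)butyl}phosphonate | COP(=O)(OC)C(CC(C)(C)O[Si](CC)(CC)CC)C1(O)[C@@]2(C)CCC[C@@]2(C)C1C(=O)C[C@]3(C)CCc4cc(OC)cc(C)c4O3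
F10 | step 10 | dimethyl {1-[(1S,2S)-2-{3-[(2S)-6-methoxy-2,8-dimethyl-3,4-dihydro-2H-chromen-2-yl]-2-oxopropyl}-1,2-dimethylcyclopentyl]-4-methyl-1-oxo-4-(triethylsilyloxy)pentan-2-yl}phosphonate | COP(=O)(OC)C(CC(C)(C)O[Si](CC)(CC)CC)C(=O)[C@@]1(C)CCC[C@@]1(C)CC(=O)C[C@]2(C)CCc3cc(OC)cc(C)c3O2
F11 | step 3 | (2R,5R)-2,5-dimethylpyrrolidine | C[C@@H]1CC[C@@H](C)N1
F12 | step 3 | (2R,5R)-1-[(1S,5S)-1,5-dimethylbicyclo[3.2.0]heptan-6-ylidene]-2,5-dimethylpyrrolidin-1-ium trifluoromethanesulfonate | C[C@@H]1CC[C@@H](C)[N+]1=C2[C@@]3(C)CCC[C@@]3(C)C2.[O-]S(=O)(=O)C(F)(F)F
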